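Watch the substrate.

| flask | substrate | reagent | catalyst | remark | time |
|---|---|---|---|---|---|
| elm | 0.020 M | 2 equiv | 15 mol% | run made earlier |  |
| larch | 0.020 M | 2 equiv | 10 mol% | run made earlier |  |
| maple | 0.020 M | 2 equiv | 22 mol% | run made earlier |  |
| oak | 0.020 M | 4 equiv | 15 mol% | run made earlier |  |
| beta | 0.020 M | 2.00 equiv | 15 mol% | a single well-mixed tank run continuously and read at steady state, 20 h in it on average |  |
| gamma | 0.020 M | 2.00 equiv | 15 mol% | everything together in a closed stirred flask, run for 20 h | 20 h |
| zeta | 0.020 M (fed, over 10.0 h) | 2.00 equiv | 15 mol% | all but substrate at the start; substrate goes in evenly over 10.0 h, the run ends at 20 h | 20 h |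
| delta | 0.020 M | 2.00 equiv (fed, over 10.0 h) | 15 mol% | a stirred flask in which reagent is dosed at a steady rate over 10.0 h without added volume, worked up at 20 h | 20 h |

| run | time / h | product / % |
|---|---|---|
| elm | 1.00 | 58.1 |
| elm | 1.33 | 69.4 |
| elm | 2.00 | 81.6 |
| elm | 3.00 | 87.7 |
| elm | 5.00 | 90.5 |
| elm | 8.00 | 91.4 |
| elm | 12.0 | 90.8 |
| larch | 2.50 | 74.0 |
| larch | 5.00 | 86.6 |
| larch | 6.00 | 86.6 |
| larch | 10.0 | 88.2 |
| larch | 12.0 | 87.6 |
| larch | 15.0 | 87.3 |
| maple | 0.833 | 67.1 |
| maple | 2.50 | 91.5 |
| maple | 5.00 | 93.4 |
| maple | 6.00 | 93.9 |
| maple | 10.0 | 93.7 |
| maple | 12.0 | 94.1 |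
| maple | 15.0 | 93.9 |
| oak | 1.33 | 84.5 |
| oak | 4.00 | 91.9 |
| oak | 8.00 | 91.7 |
| oak | 12.0 | 91.4 |
| oak | 15.0 | 90.9 |

(scatter of a reading: 0.5 percentage points)

- the stated concentrations are those of everything mixed, before any reaction; amounts are the same in each set-up
- the feed brings no volume worth counting
- the earlier runs were made in a closed, stirred flask

- the set-up with the highest amount of product at the outlet or at the end, in percent of the substrate put in ("none" if the first two lie within 2 percentage points) (beta / gamma / zeta / delta / none)
- amount of product at the outlet or at the end, in percent of the substrate put in, beta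
- amount of product at the outlet or at the end, in percent of the substrate put in, gamma
- amount of product at the outlet or at the end, in percent of the substrate put in, zeta
- amount of product at the outlet or at the end, in percent of the substrate put in, delta

- Elm levels off near 90.9 %, and the missing part is substrate lost to a side path. From larch to maple the loading rises 2.20 times and the loss at 12.0 h falls 2.10 times, so the catalyst's capture of substrate competes with that path.
- Oak, with twice the reagent, reads 91.7 % at 8.00 h where elm reads 91.4 %, so we expect dosing reagent to leave the loss alone.
- Elm, larch, maple and oak share one substrate concentration, 0.020 M, so they do not show the order of the side path; we bet that it pairs two substrate. Its rate over the capture rate then falls in step with substrate, so we take the starting value for elm as 0.182, of which a closed flask loses about half. We carry this as the loss ratio: side rate over capture rate, at the charged concentrations.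
- Elm's first reading gives a pseudo-first-order rate constant of 1.02 h⁻¹.
- In zeta, we reckon that feed and consumption balance with about 9.81 % of the charge standing as substrate, which multiplies the ratio by that share to give 1.79 %, so we reckon 98.2 % product.
- In beta, we reckon that 4.68 % of the charge stands as substrate and leaves unconverted, so we reckon 94.5 % product. We expect gamma and delta near 90.9 %, and we pick zeta.
- The forecast differs: 86.3 % for beta, 90.6 % for gamma, 90.8 % for zeta, 90.4 % for delta, best none. It adds: “A second-order side reaction can't be excluded, and would favour zeta and beta.”
- The flasks give 93.6 % for beta, 91.3 % for gamma, 99.3 % for zeta and 91.3 % for delta, best zeta.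

    substrate + catalyst → catalyst + intermediate (k = 15.0 M⁻¹ min⁻¹)
    reagent + catalyst + intermediate → catalyst + product (k = 290 M⁻² min⁻¹)
    2 substrate → homo dimer (k = 0.220 M⁻¹ min⁻¹)

- In zeta at 5.37 h the catalyst used substrate 140 times as fast as pairing did, a loss ratio of 0.719 % against our 1.79 %, with substrate at 3.68 % of the charge at 10.0 h, less than our 9.81 %. In the neighbouring flask, zeta at 0.0050 M with the same equivalents and loadings, 0.182 carries over and catalyst falls 4.00 times, so we scale the standing share to 14.7 % and the ratio to 2.68 %, and that flask stores homo dimer, counted as two, at 2.36 % after 20.0 h.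

All runs are calculated from invented constants; the scatter is artificial.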